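**Plan**
- Retrosynthesis opens the furanone ring of the 3-acyltetronic acid at the alkyl C–O bond (ring O1–C5) and at C3–C4. This gives (S)-16-methyl-3-oxooctadecanoic acid (O1, C2, C3 and the whole side chain) and a D-glycerate unit (C4, C5, CH2OH). The acid is cut further at C12–C13 of the acyl chain.
- The enabling feature is that the 4-hydroxyfuran-2(5H)-one ring is a 1,3-O,C-dinucleophile (carboxylate O1 and the doubly activated C3) joined to a 1,2-dielectrophile (acyl carbon C4 and the sp3 carbon C5 that carries CH2OH). A formal (3+2) annulation can therefore build the ring in one flask.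
- The dielectrophile is the 2,3-cyclic sulfate of methyl (R)-glycerate. The temporary dioxathiolane ring activates C5, masks the CH2OH group as a sulfate, and is removed by acid in the same pot.
- Forward order: a copper-catalysed sp3–sp3 coupling makes the anteiso acid, Masamune–Brooks homologation and hydrogenolysis give the 3-oxo acid, and the annulation closes the only ring last.
- Stereochemistry: the chain centre comes unchanged from (S)-1-bromo-2-methylbutane. C5 (S) comes from commercial D-glycerate acetonide by SN2 inversion at its (R) α-carbon.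

Key step: step 6

Remark: the target is drawn as the 4-hydroxy enol of a rapidly equilibrating 3-acyl tricarbonyl system; the route delivers that system and the drawn tautomer is used throughout.

**Step 1**
Reactants: 1 (S)-1-bromo-2-methylbutane; 2 12-bromododecanoic acid
Product: 5 (S)-14-methylhexadecanoic acid, via Grignard reagent 3 (not isolated), via chloromagnesium carboxylate 4 (not isolated)
Conditions: 1, Mg, THF, rt → 40 °C; separately 2, MeMgCl (1.0 equiv), THF, −20 °C; then Li2CuCl4 (3 mol %), 3 (1.5 equiv), −20 °C → rt; 1 M HCl
Reagents that add atoms: none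
Why: Copper-catalysed cross-coupling of a primary alkyl Grignard reagent with a primary alkyl bromide (Kochi-type, Li2CuCl4) should tolerate the magnesium carboxylate, and the stereocentre is β to magnesium and is not touched.

**Step 2**
Reactants: 5 (S)-14-methylhexadecanoic acid; 6 mono-benzyl malonate
Product: 9 benzyl (S)-16-methyl-3-oxooctadecanoate, via acyl imidazolide 7 (not isolated), via acylmalonate half ester 8 (not isolated)
Conditions: CDI (1.1 equiv), THF, rt; then 6 (2 equiv), MgCl2, Et3N, THF/MeCN, rt → 45 °C; 1 M HCl
Reagents that add atoms: none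
Why: In the Masamune–Brooks homologation the acyl imidazolide should C-acylate the magnesium enolate of the malonate half ester, and the acylmalonate should lose CO2 on acidic work-up to leave the β-keto ester; no stereocentre is involved.

**Step 3**
Reactants: 9 benzyl (S)-16-methyl-3-oxooctadecanoate
Product: 10 (S)-16-methyl-3-oxooctadecanoic acid
Conditions: H2 (1 atm), 10% Pd/C, EtOAc, rt; filtration and concentration below 25 °C; used at once
Reagents that add atoms: none
Why: Hydrogenolysis of a benzyl ester under neutral conditions should release the β-keto acid without base or heat, which holds back loss of CO2; the ketone and the remote stereocentre are inert.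

**Step 4**
Reactants: 11 methyl (R)-2,2-dimethyl-1,3-dioxolane-4-carboxylate
Product: 12 methyl (R)-2,3-dihydroxypropanoate
Conditions: Dowex 50WX8 (H+ form), MeOH, rt; filtration, evaporation
Reagents that add atoms: none
Why: Acid-catalysed transketalisation to methanol should remove the isopropylidene group while ester exchange with methanol is degenerate; no bond to C2 is broken, so the (R) configuration is kept.

**Step 5**
Reactants: 12 methyl (R)-2,3-dihydroxypropanoate
Product: 14 methyl (4R)-1,3,2-dioxathiolane-4-carboxylate 2,2-dioxide, via cyclic sulfite 13 (not isolated)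
Conditions: SOCl2 (1.2 equiv), CH2Cl2, 0 °C → reflux; evaporation; then RuCl3·3H2O (0.5 mol %), NaIO4 (1.5 equiv), MeCN/CH2Cl2/H2O, 0 °C
Reagents that add atoms: thionyl chloride, O=S(Cl)Cl; sodium periodate, [Na+].[O-]I(=O)(=O)=O
Why: Cyclic sulfite formation followed by RuO4-catalysed oxidation at sulfur is the standard route from 1,2-diols to cyclic sulfates; only O–H bonds react, so C4 stays (R).

**Step 6**
Reactants: 10 (S)-16-methyl-3-oxooctadecanoic acid; 14 methyl (4R)-1,3,2-dioxathiolane-4-carboxylate 2,2-dioxide
Product: 18 (S)-4-hydroxy-5-(hydroxymethyl)-3-[(S)-14-methylhexadecanoyl]furan-2(5H)-one (target), via cesium 3-oxo carboxylate 15 (not isolated), via ring-opened sulfate monoester 16 (not isolated), via tetronate O-sulfate 17 (not isolated)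
Conditions: 10, Cs2CO3 (0.5 equiv), DMF, 0 °C; 14 (1.1 equiv), 0 °C → rt; then KOtBu (1.5 equiv), THF, 0 °C; then 20% aq H2SO4, THF/Et2O, rt
Reagents that add atoms: none
Why: The cesium carboxylate of 10 should open cyclic sulfate 14 by SN2 attack at the ester-bearing carbon (new O1–C5 bond), and after KOtBu is added the β-keto ester enolate of 16 should attack the methyl ester carbonyl and expel methoxide (new C3–C4 bond), so the operation is a formal (3+2) annulation of an O,C-1,3-dinucleophile with a C,C-1,2-dielectrophile. The closest known reaction types are the carboxylate opening of cyclic sulfates of 2,3-dihydroxy esters at the α-carbon and the Dieckmann cyclisation of α-(3-oxoacyloxy) esters to 3-acyltetronic acids, here run in one flask. The furanone ring closes in the 5-exo-trig mode at the ester carbonyl. C5 is set as (S) by inversion at the (R) carbon of 14, which comes from D-glycerate, and the chain stereocentre is remote. The step needs attack at the α-carbon and not at the primary carbon, which the SN2-accelerating adjacent ester should secure; O- and not C-alkylation, secured by using one equivalent of base so that only the carboxylate is anionic; and acylation instead of alkylation, elimination or C5 epimerisation at the enolate stage, secured because the monoalkyl sulfate anion is a very poor leaving group and the activated methyl ester is attacked quickly at 0 °C. Dilute acid finally cleaves the sulfate at the S–O bond, leaving the CH2–O bond intact, and protonates the tetronate.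

**Compound list**
1 | (S)-1-bromo-2-methylbutane | CC[C@H](C)CBr | starting material
2 | 12-bromododecanoic acid | OC(=O)CCCCCCCCCCCBr | starting material
3 | (S)-2-methylbutylmagnesium bromide | CC[C@H](C)C[Mg]Br | intermediate
4 | chloromagnesium 12-bromododecanoate | BrCCCCCCCCCCCC(=O)O[Mg]Cl | intermediate
5 | (S)-14-methylhexadecanoic acid | CC[C@H](C)CCCCCCCCCCCCC(=O)O | intermediate
6 | mono-benzyl malonate (3-(benzyloxy)-3-oxopropanoic acid) | OC(=O)CC(=O)OCc1ccccc1 | starting material
7 | 1-[(S)-14-methylhexadecanoyl]-1H-imidazole | CC[C@H](C)CCCCCCCCCCCCC(=O)n1ccnc1 | intermediate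
8 | 3-(benzyloxy)-2-[(S)-14-methylhexadecanoyl]-3-oxopropanoic acid (magnesium chelate in the flask; C2 enolised and not defined) | CC[C@H](C)CCCCCCCCCCCCC(=O)C(C(=O)O)C(=O)OCc1ccccc1 | intermediate
9 | benzyl (S)-16-methyl-3-oxooctadecanoate | CC[C@H](C)CCCCCCCCCCCCC(=O)CC(=O)OCc1ccccc1 | intermediate
10 | (S)-16-methyl-3-oxooctadecanoic acid | CC[C@H](C)CCCCCCCCCCCCC(=O)CC(=O)O | intermediate
11 | methyl (R)-2,2-dimethyl-1,3-dioxolane-4-carboxylate | COC(=O)[C@H]1COC(C)(C)O1 | starting material
12 | methyl (R)-2,3-dihydroxypropanoate | COC(=O)[C@H](O)CO | intermediate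
13 | methyl (4R)-1,3,2-dioxathiolane-4-carboxylate 2-oxide (both epimers at sulfur) | COC(=O)[C@H]1COS(=O)O1 | intermediate
14 | methyl (4R)-1,3,2-dioxathiolane-4-carboxylate 2,2-dioxide | COC(=O)[C@H]1COS(=O)(=O)O1 | intermediate
15 | cesium (S)-16-methyl-3-oxooctadecanoate | CC[C@H](C)CCCCCCCCCCCCC(=O)CC(=O)[O-].[Cs+] | intermediate
16 | cesium (S)-3-methoxy-2-{[(S)-16-methyl-3-oxooctadecanoyl]oxy}-3-oxopropyl sulfate | CC[C@H](C)CCCCCCCCCCCCC(=O)CC(=O)O[C@@H](COS(=O)(=O)[O-])C(=O)OC.[Cs+] | intermediate
17 | potassium cesium salt of (S)-3-[(S)-14-methylhexadecanoyl]-5-[(sulfonatooxy)methyl]tetronate | CC[C@H](C)CCCCCCCCCCCCC(=O)C1=C([O-])[C@H](COS(=O)(=O)[O-])OC1=O.[K+].[Cs+] | intermediate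
18 | (S)-4-hydroxy-5-(hydroxymethyl)-3-[(S)-14-methylhexadecanoyl]furan-2(5H)-one | CC[C@H](C)CCCCCCCCCCCCC(=O)C1=C(O)[C@H](CO)OC1=O | target

**Count**
Total steps: 6. Longest linear sequence: 4 (steps 1, 2, 3, 6); steps 4 and 5 form the second branch.

**Steps most likely to fail**

Step 6. The carboxylate may attack the primary carbon of the cyclic sulfate in competition with the α-carbon, the 3-oxo carboxylate may lose CO2 before it is alkylated, or C5 may epimerise under the Dieckmann base. The fallback makes the two bonds one after the other, with an electrophile that has a single reactive carbon. It sets out from 12 and 15 and comes back at 18. Selective tritylation of the primary hydroxyl of 12 (Ph3CCl, Et3N, cat. DMAP, CH2Cl2) should give methyl (R)-2-hydroxy-3-(trityloxy)propanoate F1. Tf2O and 2,6-lutidine in CH2Cl2 at −78 °C should give methyl (R)-2-{[(trifluoromethyl)sulfonyl]oxy}-3-(trityloxy)propanoate F2. Carboxylate 15 should displace the triflate with inversion in DMF at −20 °C to give methyl (S)-2-{[(S)-16-methyl-3-oxooctadecanoyl]oxy}-3-(trityloxy)propanoate F3. Bu4NF in THF should bring about the Dieckmann cyclisation to (S)-4-hydroxy-3-[(S)-14-methylhexadecanoyl]-5-[(trityloxy)methyl]furan-2(5H)-one F4, and CF3CO2H in wet CH2Cl2 should remove the trityl group to give 18.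

Step 1. Homocoupling and reduction of the Grignard reagent, or slow coupling of the poorly soluble magnesium carboxylate, may erode the chain-joining step. The fallback joins the chain by olefination instead. It sets out from 2 and comes back at 5. Heating 2 with PPh3 in MeCN should give (11-carboxyundecyl)triphenylphosphonium bromide F5. Commercial (S)-2-methylbutan-1-ol (CC[C@H](C)CO) is oxidised (TEMPO, NaOCl, KBr, CH2Cl2/H2O, 0 °C) to (S)-2-methylbutanal F6, which is used cold and at once. The ylide from F5 and NaN(SiMe3)2 (2 equiv, THF, −78 °C) should give, in a Wittig reaction, (S,Z)-14-methylhexadec-12-enoic acid F7. Diimide reduction (TsNHNH2, NaOAc, aq THF, reflux), which avoids double-bond migration at the allylic stereocentre, should then give 5.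

Step 3. The free 3-oxo acid may lose CO2 during catalyst filtration and concentration. The fallback never forms the free acid. It sets out from 9 and comes back at 15. Saponification of 9 with CsOH·H2O (1.0 equiv, THF/H2O, 0 °C → rt), extraction of the benzyl alcohol with Et2O and freeze-drying should deliver the cesium salt 15 directly, which enters step 6 without Cs2CO3. This fallback makes no new compound (F0).

**Further compounds**
F1 | step 6 | methyl (R)-2-hydroxy-3-(trityloxy)propanoate | COC(=O)[C@H](O)COC(c1ccccc1)(c1ccccc1)c1ccccc1
F2 | step 6 | methyl (R)-2-{[(trifluoromethyl)sulfonyl]oxy}-3-(trityloxy)propanoate | COC(=O)[C@H](OS(=O)(=O)C(F)(F)F)COC(c1ccccc1)(c1ccccc1)c1ccccc1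
F3 | step 6 | methyl (S)-2-{[(S)-16-methyl-3-oxooctadecanoyl]oxy}-3-(trityloxy)propanoate | CC[C@H](C)CCCCCCCCCCCCC(=O)CC(=O)O[C@@H](COC(c1ccccc1)(c1ccccc1)c1ccccc1)C(=O)OC
F4 | step 6 | (S)-4-hydroxy-3-[(S)-14-methylhexadecanoyl]-5-[(trityloxy)methyl]furan-2(5H)-one | CC[C@H](C)CCCCCCCCCCCCC(=O)C1=C(O)[C@H](COC(c2ccccc2)(c2ccccc2)c2ccccc2)OC1=O
F5 | step 1 | (11-carboxyundecyl)triphenylphosphonium bromide | OC(=O)CCCCCCCCCCC[P+](c1ccccc1)(c1ccccc1)c1ccccc1.[Br-]
F6 | step 1 | (S)-2-methylbutanal | CC[C@H](C)C=O
F7 | step 1 | (S,Z)-14-methylhexadec-12-enoic acid | CC[C@H](C)/C=C\CCCCCCCCCCC(=O)O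
F0 | step 3 | none | none
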